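The cyclohexane ring (C1 = C(Me)OH, C2 = CH carrying the pentenyl chain, C3 = quaternary carbon, C4 = CHBr, C5, C6) is cut at C1–C2 and C3–C4. A catalyst-controlled [4+2] cycloaddition joins the (E)-2-methyl enal obtained by allylic oxidation of (S)-linalool (C2, C3, the C3 methyl, both side-chain stubs and the remote carbinol) with the silyloxyfuran of α-angelica lactone (C1 methyl, C1, C6, C5, C4). It exploits the 1,4-relationship of the C1 oxygen and the C4 heteroatom: the furan oxygen becomes the C1 carbinol oxygen, the lactone carbonyl the C4 ketone, and the bridged adduct opens to a cyclohexenone with C1, C2 and C3 set at once. C4–Br follows by reduction and inversion.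

Key step: step 4

Assumption: (S)-(+)-linalool of high enantiomeric purity is taken as a commercial chiral-pool material.

Abbreviations: TBS = tert-butyldimethylsilyl; R = (3S)-3-(TBS-oxy)-3-methylpent-4-en-1-yl. Ring positions C1–C6 are those defined in the first paragraph.

Step 1
Reactants: 1 (S)-(+)-linalool, (3S)-3,7-dimethylocta-1,6-dien-3-ol
Product: 2 (3S)-3-(TBS-oxy)-3,7-dimethylocta-1,6-diene
Conditions: TBSOTf, 2,6-lutidine, CH2Cl2, −78 → 0 °C
Reagents that add atoms: tert-butyldimethylsilyl triflate, CC(C)(C)[Si](C)(C)OS(=O)(=O)C(F)(F)F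
Why: O-silylation of a tertiary alcohol with a silyl triflate and a hindered base leaves the stereocentre untouched and masks the acid-sensitive tertiary allylic alcohol for the Lewis-acid, ylide and Appel steps.

Step 2
Reactants: 2 (3S)-3-(TBS-oxy)-3,7-dimethylocta-1,6-diene
Product: 4 (2E,6S)-6-(TBS-oxy)-2,6-dimethylocta-2,7-dienal, via allylic alcohol 3 (not isolated)
Conditions: SeO2 (cat.), t-BuOOH, salicylic acid (cat.), CH2Cl2, rt; then MnO2, CH2Cl2, rt
Reagents that add atoms: selenium dioxide, O=[Se]=O (delivers the new oxygen atom); tert-butyl hydroperoxide, CC(C)(C)OO (terminal oxidant that regenerates SeO2)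
Why: The Riley-type allylic oxidation (ene reaction, then [2,3]-sigmatropic shift) attacks the (E)-methyl group of the trisubstituted alkene selectively, the vinyl group having no allylic hydrogen, and MnO2 takes the allylic alcohol on to the (E)-enal without changing the alkene geometry.

Step 3
Reactants: 5 α-angelica lactone, 5-methylfuran-2(3H)-one
Product: 6 tert-butyldimethyl[(5-methylfuran-2-yl)oxy]silane
Conditions: TBSOTf, Et3N, CH2Cl2, 0 °C
Reagents that add atoms: tert-butyldimethylsilyl triflate, CC(C)(C)[Si](C)(C)OS(=O)(=O)C(F)(F)F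
Why: Soft enolisation of the β,γ-unsaturated lactone and O-silylation give the aromatic 2-silyloxyfuran, the standard preparation of silyl dienolates of butenolides.

Step 4
Reactants: 4 (2E,6S)-6-(TBS-oxy)-2,6-dimethylocta-2,7-dienal; 6 tert-butyldimethyl[(5-methylfuran-2-yl)oxy]silane
Product: 8 5-(TBS-oxy)-1,5-dimethyl-2-oxo-6-R-cyclohex-3-ene-1-carbaldehyde (C1 methyl, C5 methyl and C6 chain R on one ring face; formyl and C5 silyloxy on the other), via oxanorbornene adduct 7 (not isolated)
Conditions: (S)-B-(o-tolyl)oxazaborolidine from (S)-α,α-diphenylprolinol (20 mol%), HNTf2 (18 mol%), CH2Cl2, −78 → −40 °C; then 0 °C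
Reagents that add atoms: none
Why: Proposed new method: the HNTf2-activated oxazaborolidine binds the formyl group of 4 (s-trans enal, formyl C–H···O contact), the methyl-bearing terminus C5 of the silyl dienolate 6 attacks the enal β-carbon while the ketene-acetal carbon C2 of 6 closes onto the α-carbon in an asynchronous [4+2] cycloaddition, and on warming the acid ionises the bridged silyl ketal 7 at its bridge C–O bond so that the silyl group passes to the tertiary alkoxide and the enone appears. The closest known reaction types are the oxazaborolidinium-catalysed Diels–Alder reaction of 2-substituted and 2,3-disubstituted acroleins with furan or silyloxydienes and the thermal [4+2] cycloaddition/bridge opening of 2-silyloxyfurans with electron-poor alkenes. The six-membered carbocycle is closed by an intermolecular suprafacial cycloaddition (4π furan, 2π enal), first as a 7-oxanorbornene whose oxygen bridge is then cleaved, so no further ring closure is involved. Ring C1 is fixed because the furan oxygen must sit on the bridge side and its methyl outside, ring C2 and C3 are fixed relative to each other by the (E)-geometry of 4, and relative to C1 by the exo position of the formyl group (syn to the oxygen bridge) that 2-methyl enals prefer. The absolute sense comes from the (S)-catalyst, which in the accepted pre-transition-state model shields one face and leaves the Re face at C2 and the Si face at C3 of enal 4 open, so the remote carbinol centre of 4 plays no part. The step needs cycloaddition across C=C in preference to vinylogous aldol addition at C=O and the regiochemistry furan C5 to β-carbon; the α-methyl branch and the low temperature are relied on for the first, and the polarisation of the silyl dienolate (nucleophilic at the methyl-bearing terminus) for the second.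

Step 5
Reactants: 8 5-(TBS-oxy)-1,5-dimethyl-2-oxo-6-R-cyclohex-3-ene-1-carbaldehyde
Product: 9 4-(TBS-oxy)-6-(2-methoxyethenyl)-4,6-dimethyl-5-R-cyclohex-2-en-1-one (E/Z mixture at the enol ether; ring configuration as in 8)
Conditions: MeOCH2PPh3Cl, KHMDS, THF, −78 → 0 °C
Reagents that add atoms: (methoxymethyl)triphenylphosphonium chloride, COC[P+](c1ccccc1)(c1ccccc1)c1ccccc1.[Cl-]
Why: Wittig olefination; the aldehyde is far more electrophilic than the hindered enone carbonyl, neither carbonyl has an enolisable α-hydrogen, and the silylated C1 oxygen cannot start a retro-Claisen cleavage of the β-keto aldehyde.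

Step 6
Reactants: 9 4-(TBS-oxy)-6-(2-methoxyethenyl)-4,6-dimethyl-5-R-cyclohex-2-en-1-one
Product: 10 2-[5-(TBS-oxy)-1,5-dimethyl-2-oxo-6-R-cyclohex-3-en-1-yl]acetaldehyde
Conditions: 1 M HCl, THF, 0 °C → rt
Reagents that add atoms: water, O
Why: Acid hydrolysis of the enol ether (protonation, hemiacetal, loss of methanol) gives the homologous aldehyde; tertiary TBS ethers tolerate dilute acid, and the ketone, flanked by a quaternary carbon and a vinylic CH, cannot enolise into an aldol reaction.

Step 7
Reactants: 10 2-[5-(TBS-oxy)-1,5-dimethyl-2-oxo-6-R-cyclohex-3-en-1-yl]acetaldehyde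
Product: 11 6-allyl-4-(TBS-oxy)-4,6-dimethyl-5-R-cyclohex-2-en-1-one
Conditions: MePPh3Br, KHMDS, THF, −78 → 0 °C
Reagents that add atoms: methyltriphenylphosphonium bromide, C[P+](c1ccccc1)(c1ccccc1)c1ccccc1.[Br-]
Why: Wittig methylenation converts the aldehyde selectively, the hindered enone carbonyl being much slower, and completes an allyl group on the quaternary carbon C3.

Step 8
Reactants: 11 6-allyl-4-(TBS-oxy)-4,6-dimethyl-5-R-cyclohex-2-en-1-one
Product: 12 2-allyl-4-(TBS-oxy)-2,4-dimethyl-3-R-cyclohexan-1-one
Conditions: Cu(OAc)2·H2O (5 mol%), 1,2-bis(diphenylphosphino)benzene (5 mol%), (EtO)2MeSiH, t-BuOH, toluene, rt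
Reagents that add atoms: none
Why: Stryker-type conjugate reduction: phosphine-ligated copper hydride adds hydride to the enone β-carbon and tert-butanol protonates the copper enolate, while isolated terminal alkenes and silyl ethers are inert.

Step 9
Reactants: 12 2-allyl-4-(TBS-oxy)-2,4-dimethyl-3-R-cyclohexan-1-one
Product: 13 2-allyl-4-(TBS-oxy)-2,4-dimethyl-3-R-cyclohexan-1-ol (hydroxyl cis to the allyl and silyloxy groups, trans to the C2 methyl of this name)
Conditions: (S)-2-methyl-CBS-oxazaborolidine (50 mol%), catecholborane, toluene, −78 → −40 °C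
Reagents that add atoms: none
Why: Corey–Bakshi–Shibata reduction: the catalyst tells the quaternary ring C3 side (large) from the C5 methylene side (small), and the (S)-catalyst should deliver hydride to the ring face that carries the C3 methyl, which sets ring C4 with the hydroxyl on the opposite face; catecholborane does not hydroborate the alkenes at low temperature.

Step 10
Reactants: 13 2-allyl-4-(TBS-oxy)-2,4-dimethyl-3-R-cyclohexan-1-ol
Product: 14 {[3-allyl-4-bromo-1,3-dimethyl-2-R-cyclohexyl]oxy}(tert-butyl)dimethylsilane (bromine cis to the C3 methyl, trans to the allyl group and to the C1 oxygen)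
Conditions: CBr4, PPh3, pyridine, toluene, 0 → 60 °C
Reagents that add atoms: carbon tetrabromide, BrC(Br)(Br)Br
Why: Appel reaction; bromide displaces the axial alkoxyphosphonium group by SN2 with inversion, which gives the equatorial C4 bromide of the target configuration, and the neutral conditions spare the silyl ethers and alkenes.

Step 11
Reactants: 14 {[3-allyl-4-bromo-1,3-dimethyl-2-R-cyclohexyl]oxy}(tert-butyl)dimethylsilane; 15 2-methylbut-3-en-2-ol
Product: 16 (E)-5-[6-bromo-3-(TBS-oxy)-1,3-dimethyl-2-R-cyclohexyl]-2-methylpent-3-en-2-ol (bis-TBS ether of the target)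
Conditions: second-generation Hoveyda–Grubbs catalyst (5 mol%), 15 (10 equiv), CH2Cl2, 40 °C
Reagents that add atoms: none
Why: Olefin cross-metathesis of the unhindered allyl group with the tertiary allylic alcohol 15, which is slow to homodimerise, should give the (E)-disubstituted alkene, while the vinyl group next to the silylated quaternary carbinol is too hindered to take part.

Step 12
Reactants: 16 bis-TBS ether of the target
Product: 17 (1S,2S,3S,4S)-4-bromo-2-[(3S)-3-hydroxy-3-methylpent-4-en-1-yl]-3-[(2E)-4-hydroxy-4-methylpent-2-en-1-yl]-1,3-dimethylcyclohexan-1-ol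
Conditions: HF·pyridine, pyridine, THF, 0 °C → rt
Reagents that add atoms: none
Why: Fluoride-induced cleavage of both tertiary silyl ethers under weakly acidic, buffered conditions avoids a free alkoxide that could displace the trans-1,4 bromide and keeps the tertiary allylic alcohols intact.

Compound list
1 | (S)-(+)-linalool, (3S)-3,7-dimethylocta-1,6-dien-3-ol | C=C[C@@](C)(O)CCC=C(C)C | starting material
2 | (3S)-3-(TBS-oxy)-3,7-dimethylocta-1,6-diene | C=C[C@@](C)(O[Si](C)(C)C(C)(C)C)CCC=C(C)C | intermediate
3 | (2E,6S)-6-(TBS-oxy)-2,6-dimethylocta-2,7-dien-1-ol (not isolated) | C=C[C@@](C)(O[Si](C)(C)C(C)(C)C)CC/C=C(\C)CO | intermediate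
4 | (2E,6S)-6-(TBS-oxy)-2,6-dimethylocta-2,7-dienal | C=C[C@@](C)(O[Si](C)(C)C(C)(C)C)CC/C=C(\C)C=O | intermediate
5 | α-angelica lactone, 5-methylfuran-2(3H)-one | CC1=CCC(=O)O1 | starting material
6 | tert-butyldimethyl[(5-methylfuran-2-yl)oxy]silane | Cc1ccc(O[Si](C)(C)C(C)(C)C)o1 | intermediate
7 | 1-(TBS-oxy)-2,4-dimethyl-3-R-7-oxabicyclo[2.2.1]hept-5-ene-2-carbaldehyde, formyl exo (syn to the oxygen bridge), C2 methyl and C3 chain endo (not isolated) | C=C[C@@](C)(O[Si](C)(C)C(C)(C)C)CC[C@H]1[C@](C)(C=O)[C@@]2(O[Si](C)(C)C(C)(C)C)C=C[C@]1(C)O2 | intermediate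
8 | 5-(TBS-oxy)-1,5-dimethyl-2-oxo-6-R-cyclohex-3-ene-1-carbaldehyde; both methyls and R on one face, formyl and silyloxy on the other | C=C[C@@](C)(O[Si](C)(C)C(C)(C)C)CC[C@H]1[C@](C)(C=O)C(=O)C=C[C@]1(C)O[Si](C)(C)C(C)(C)C | intermediate
9 | 4-(TBS-oxy)-6-(2-methoxyethenyl)-4,6-dimethyl-5-R-cyclohex-2-en-1-one (E/Z mixture at the enol ether) | C=C[C@@](C)(O[Si](C)(C)C(C)(C)C)CC[C@H]1[C@](C)(C=COC)C(=O)C=C[C@]1(C)O[Si](C)(C)C(C)(C)C | intermediate
10 | 2-[5-(TBS-oxy)-1,5-dimethyl-2-oxo-6-R-cyclohex-3-en-1-yl]acetaldehyde | C=C[C@@](C)(O[Si](C)(C)C(C)(C)C)CC[C@H]1[C@](C)(CC=O)C(=O)C=C[C@]1(C)O[Si](C)(C)C(C)(C)C | intermediate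
11 | 6-allyl-4-(TBS-oxy)-4,6-dimethyl-5-R-cyclohex-2-en-1-one | C=C[C@@](C)(O[Si](C)(C)C(C)(C)C)CC[C@H]1[C@](C)(CC=C)C(=O)C=C[C@]1(C)O[Si](C)(C)C(C)(C)C | intermediate
12 | 2-allyl-4-(TBS-oxy)-2,4-dimethyl-3-R-cyclohexan-1-one | C=C[C@@](C)(O[Si](C)(C)C(C)(C)C)CC[C@H]1[C@](C)(CC=C)C(=O)CC[C@]1(C)O[Si](C)(C)C(C)(C)C | intermediate
13 | 2-allyl-4-(TBS-oxy)-2,4-dimethyl-3-R-cyclohexan-1-ol, hydroxyl cis to allyl and silyloxy | C=C[C@@](C)(O[Si](C)(C)C(C)(C)C)CC[C@H]1[C@](C)(CC=C)[C@H](O)CC[C@]1(C)O[Si](C)(C)C(C)(C)C | intermediate
14 | {[3-allyl-4-bromo-1,3-dimethyl-2-R-cyclohexyl]oxy}(tert-butyl)dimethylsilane, bromine cis to the C3 methyl and trans to the C1 oxygen | C=C[C@@](C)(O[Si](C)(C)C(C)(C)C)CC[C@H]1[C@](C)(CC=C)[C@@H](Br)CC[C@]1(C)O[Si](C)(C)C(C)(C)C | intermediate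
15 | 2-methylbut-3-en-2-ol | C=CC(C)(C)O | starting material
16 | bis-TBS ether of the target, (E)-5-[6-bromo-3-(TBS-oxy)-1,3-dimethyl-2-R-cyclohexyl]-2-methylpent-3-en-2-ol | C=C[C@@](C)(O[Si](C)(C)C(C)(C)C)CC[C@H]1[C@](C)(C/C=C/C(C)(C)O)[C@@H](Br)CC[C@]1(C)O[Si](C)(C)C(C)(C)C | intermediate
17 | (1S,2S,3S,4S)-4-bromo-2-[(3S)-3-hydroxy-3-methylpent-4-en-1-yl]-3-[(2E)-4-hydroxy-4-methylpent-2-en-1-yl]-1,3-dimethylcyclohexan-1-ol | C=C[C@@](C)(O)CC[C@H]1[C@](C)(C/C=C/C(C)(C)O)[C@@H](Br)CC[C@]1(C)O | target

Total step count: 12. Longest linear sequence: 11 steps (steps 1, 2 and 4 to 12, from 1 to 17).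

Steps most likely to fail

Step 4 (proposed new method). The furan may add at the formyl carbon (vinylogous aldol) instead of across the C=C bond, the sequence may stop after the first C–C bond by silyl transfer to the enolate, or face control by the catalyst may be incomplete. The fallback uses known chemistry and sets out from 4 and 6. They are combined without catalyst under high pressure (CH2Cl2, about 12 kbar, rt), the known thermal Diels–Alder mode of 2-silyloxyfurans with electron-poor alkenes, in which no Lewis acid is present to promote carbonyl addition. This gives adduct 7 together with its counterpart of opposite ring chirality. Catalytic TBSOTf then opens both bridges, and 8 is separated by chromatography from the ring-enantiomeric diastereomer F1. The route is rejoined at 8.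

Step 10. At the neopentyl centre, E2 loss of the activated axial oxygen toward a C4=C5 alkene or a 1,2-methyl shift from the neighbouring quaternary carbon may outrun substitution. The fallback sets out from ketone 12 and sets C4 by radical hydrogen transfer instead of SN2. Hydrazine hydrate in hot ethanol gives the hydrazone F2. CuBr2 and LiOt-Bu convert it into the geminal dibromide F3 (known conversion of hydrazones into gem-dihalides). One equivalent of Bu3SnH with Et3B/air at low temperature removes one bromine through the α-bromo radical, which should take up hydrogen on the face away from the C3 methyl and leave bromine equatorial. This comes back to the route at 14.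

Step 9. The substrate's own bias (axial hydride delivery on the face away from the C3 methyl) may override the catalyst, or the hindered ketone may react too slowly. The fallback sets out from 12 and corrects the configuration by inversion. NaBH4 in methanol should give the C4-epimeric alcohol F4. A Mitsunobu reaction with 4-nitrobenzoic acid, PPh3 and DIAD inverts C4 to the 4-nitrobenzoate F5. K2CO3 in methanol then releases the alcohol, and the route is rejoined at 13.

Further compounds
F1 | step 4 | diastereomer of 8 with all three ring stereocentres inverted and the side-chain carbinol unchanged | C=C[C@@](C)(O[Si](C)(C)C(C)(C)C)CC[C@@H]1[C@@](C)(C=O)C(=O)C=C[C@@]1(C)O[Si](C)(C)C(C)(C)C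
F2 | step 10 | hydrazone of ketone 12 | C=C[C@@](C)(O[Si](C)(C)C(C)(C)C)CC[C@H]1[C@](C)(CC=C)C(=NN)CC[C@]1(C)O[Si](C)(C)C(C)(C)C
F3 | step 10 | geminal dibromide at ring C4, {[3-allyl-4,4-dibromo-1,3-dimethyl-2-R-cyclohexyl]oxy}(tert-butyl)dimethylsilane | C=C[C@@](C)(O[Si](C)(C)C(C)(C)C)CC[C@H]1[C@](C)(CC=C)C(Br)(Br)CC[C@]1(C)O[Si](C)(C)C(C)(C)C
F4 | step 9 | epimer of 13 at the carbinol carbon (hydroxyl cis to the neighbouring methyl) | C=C[C@@](C)(O[Si](C)(C)C(C)(C)C)CC[C@H]1[C@](C)(CC=C)[C@@H](O)CC[C@]1(C)O[Si](C)(C)C(C)(C)C
F5 | step 9 | 4-nitrobenzoate of 13 (carbinol configuration as in 13) | C=C[C@@](C)(O[Si](C)(C)C(C)(C)C)CC[C@H]1[C@](C)(CC=C)[C@H](OC(=O)c2ccc(cc2)[N+](=O)[O-])CC[C@]1(C)O[Si](C)(C)C(C)(C)C
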